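**Retrosynthetic overview**

- The target is cut at the C7'–C8' single bond into a C30 allylic sulfone (from β-apo-8'-carotenal) and a C10 aldehyde (from (S)-citronellal). The sulfonyl group makes the former carbonyl carbon C8' a nucleophile that attacks the carbonyl carbon C7'.
- The retro chromophore is not built bond by bond. After the coupling, loss of acetate and then of sulfinate (a vinylogous elimination that takes H4 of ring A) shifts all ten chain double bonds by one position.
- Ring A comes preformed in commercial β-apo-8'-carotenal. Ring B is closed first, by cationic cyclization of citronellal enol acetate, before the fragments are joined; no ring is formed afterwards.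
- The only stereocentre (C5', S) is the citronellal stereocentre and is never part of a reacting centre.

Assumption: commercial β-apo-8'-carotenal (colourant E 160e) is the all-E isomer and (S)-(−)-citronellal is used at its supplied enantiomeric purity, which the target inherits; carotenoid numbering is used (ring A = C1–C6, chain C7…C15, C15'…C7', ring B = C1'–C6').

**Route**

Step 1
Reactants: 1 (S)-(−)-citronellal [(3S)-3,7-dimethyloct-6-enal]
Product: 2 (3S)-3,7-dimethylocta-1,6-dien-1-yl acetate (E/Z mixture at C1=C2)
Conditions: Ac2O, KOAc (cat.), Et3N, 120 °C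
Reagents that add atoms: acetic anhydride, CC(=O)OC(C)=O
Why: Enol acetate formation (O-acylation of the aldehyde enolate) masks the aldehyde as a weakly nucleophilic alkene; the stereocentre is β to the carbonyl, cannot enolize and stays (S), and both alkene isomers converge in step 2.

Step 2
Reactants: 2 (3S)-3,7-dimethylocta-1,6-dien-1-yl acetate
Product: 4 (1R,6S)-2,2,6-trimethylcyclohexane-1-carbaldehyde (trans), via hemiacylal acetate 3 (not isolated)
Conditions: 85% H3PO4, toluene, 90 °C; then H2O
Reagents that add atoms: water, O
Why: Brønsted-acid cation–olefin cyclization: Markovnikov protonation of the trisubstituted alkene gives a tertiary cation that the enol acetate carbon captures through a chair transition state with the methyl group equatorial, so the new C1 centre is mainly trans (R) while the citronellal centre is carried over as C6 (S); water opens the acetoxycarbenium ion to hemiacylal 3, which loses acetic acid, and C1 becomes sp2 in step 5 so its configuration does not matter.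

Step 3
Reactants: 5 all-E β-apo-8'-carotenal
Product: 6 all-E β-apo-8'-carotenol
Conditions: NaBH4, THF–EtOH, 0 °C, dark
Reagents that add atoms: none
Why: Chemoselective 1,2-hydride reduction of a polyenal (the retinal → retinol reaction); no stereocentre is formed and the all-E nonaene is untouched.

Step 4
Reactants: 6 all-E β-apo-8'-carotenol
Product: 7 all-E β-apo-8'-carotenyl phenyl sulfone
Conditions: PhSO2Na (3 equiv), AcOH–i-PrOH (1:3), 25 °C, dark
Reagents that add atoms: sodium benzenesulfinate, [Na+].[O-]S(=O)c1ccccc1
Why: SN1-type dehydrative sulfination of an allylic alcohol (the Julia route to terpenoid allyl sulfones): acetic acid ionizes the polyenylic alcohol and the ambident sulfinate binds through sulfur at the terminal carbon C8', which keeps the nonaene conjugated and all-E; no stereocentre is formed.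

Step 5
Reactants: 7 all-E β-apo-8'-carotenyl phenyl sulfone; 4 (1R,6S)-2,2,6-trimethylcyclohexane-1-carbaldehyde
Product: 13 (5'S)-4,5'-retro-β,β-carotene (all-E, the target), via lithiated sulfone 8 (not isolated), via lithium alkoxide 9 (not isolated), via acetoxy sulfone 10 (not isolated), via vinyl sulfone 11 (not isolated), via allyl sulfone 12 (not isolated)
Conditions: n-BuLi (1.05 equiv), THF, −78 °C; 4 (1.3 equiv); Ac2O (1.5 equiv), −78 → 0 °C; t-BuOK (6 equiv), 0 → 25 °C, Ar, dark; crystallization (CH2Cl2–MeOH)
Reagents that add atoms: none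
Why: Proposed new method: the sulfonyl group reverses the polarity of C8' (a carbonyl carbon in 5), so lithiated sulfone 8 adds through its α-carbon to the carbonyl carbon C7' of 4 as in a Julia coupling and alkoxide 9 is fixed as acetate 10; t-BuOK then removes acetate by E1cB (11), moves the double bond into the ring-B exocyclic position by the usual vinyl → allyl sulfone shift (12, chain syn to C5' for minimal allylic strain), and, because C8' has no hydrogen-bearing neighbour, the sulfinate can only leave by a vinylogous E1cB through the nonaene after loss of H4 of ring A, the proton that gives the most delocalized carbanion (the site deprotonated in the base-induced β-ionone → retro-ionone shift), which moves all ten chain double bonds into the retro pattern with the s-trans single bonds becoming E double bonds; the closest known reaction type is Otera's one-pot double elimination, whose 1,6-loss of sulfinate in the vitamin A synthesis is stretched here to a 1,20-loss, and no stereocentre is formed, the C5' centre being kept because its C–H lies in the plane of the C6'=C7' bond and should be the slowest allylic hydrogen to exchange.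

**Compound list**

1 | (S)-(−)-citronellal, (3S)-3,7-dimethyloct-6-enal | C[C@@H](CCC=C(C)C)CC=O | starting material
2 | (3S)-3,7-dimethylocta-1,6-dien-1-yl acetate (citronellal enol acetate, E/Z mixture at C1=C2) | CC(=O)OC=C[C@@H](C)CCC=C(C)C | intermediate
3 | hydroxy[(1R,6S)-2,2,6-trimethylcyclohexyl]methyl acetate (hemiacylal, either configuration at the carbinol carbon) | CC(=O)OC(O)[C@@H]1[C@@H](C)CCCC1(C)C | intermediate
4 | (1R,6S)-2,2,6-trimethylcyclohexane-1-carbaldehyde (trans; ring B plus C7') | O=C[C@@H]1[C@@H](C)CCCC1(C)C | intermediate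
5 | all-E β-apo-8'-carotenal, (2E,4E,6E,8E,10E,12E,14E,16E)-2,6,11,15-tetramethyl-17-(2,6,6-trimethylcyclohex-1-en-1-yl)heptadeca-2,4,6,8,10,12,14,16-octaenal | CC1=C(C(C)(C)CCC1)/C=C/C(C)=C/C=C/C(C)=C/C=C/C=C(C)/C=C/C=C(C)/C=O | starting material
6 | all-E β-apo-8'-carotenol (the primary allylic alcohol, C8'H2OH) | CC1=C(C(C)(C)CCC1)/C=C/C(C)=C/C=C/C(C)=C/C=C/C=C(C)/C=C/C=C(C)/CO | intermediate
7 | all-E β-apo-8'-carotenyl phenyl sulfone (C8'H2–SO2Ph) | CC1=C(C(C)(C)CCC1)/C=C/C(C)=C/C=C/C(C)=C/C=C/C=C(C)/C=C/C=C(C)/CS(=O)(=O)c1ccccc1 | intermediate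
8 | 8'-lithio derivative of 7 (α-sulfonyl carbanion at C8') | CC1=C(C(C)(C)CCC1)/C=C/C(C)=C/C=C/C(C)=C/C=C/C=C(C)/C=C/C=C(C)/C([Li])S(=O)(=O)c1ccccc1 | intermediate
9 | lithium (5'S,6'R)-8'-(phenylsulfonyl)-5',6',7',8'-tetrahydro-β,β-caroten-7'-olate (mixture at C7' and C8') | CC1=C(C(C)(C)CCC1)/C=C/C(C)=C/C=C/C(C)=C/C=C/C=C(C)/C=C/C=C(C)/C(S(=O)(=O)c1ccccc1)C(O[Li])[C@@H]2[C@@H](C)CCCC2(C)C | intermediate
10 | (5'S,6'R)-8'-(phenylsulfonyl)-5',6',7',8'-tetrahydro-β,β-caroten-7'-yl acetate (mixture at C7' and C8') | CC1=C(C(C)(C)CCC1)/C=C/C(C)=C/C=C/C(C)=C/C=C/C=C(C)/C=C/C=C(C)/C(S(=O)(=O)c1ccccc1)C(OC(C)=O)[C@@H]2[C@@H](C)CCCC2(C)C | intermediate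
11 | (5'S)-8'-(phenylsulfonyl)-5',6'-dihydro-β,β-carotene (vinyl sulfone, C7'=C8' of either geometry, C6' as in 4) | CC1=C(C(C)(C)CCC1)/C=C/C(C)=C/C=C/C(C)=C/C=C/C=C(C)/C=C/C=C(C)/C(=C[C@@H]2[C@@H](C)CCCC2(C)C)S(=O)(=O)c1ccccc1 | intermediate
12 | (5'S)-8'-(phenylsulfonyl)-5',8'-dihydro-β,β-carotene (allyl sulfone, exocyclic C6'=C7' with the chain syn to C5', either configuration at C8') | CC1=C(C(C)(C)CCC1)/C=C/C(C)=C/C=C/C(C)=C/C=C/C=C(C)/C=C/C=C(C)/C(S(=O)(=O)c1ccccc1)/C=C2\[C@@H](C)CCCC2(C)C | intermediate
13 | (5'S)-4,5'-retro-β,β-carotene, all-E (6E,6'E) | CC1=CCCC(C)(C)\C1=C/C=C(C)/C=C/C=C(C)/C=C/C=C/C(C)=C/C=C/C(C)=C/C=C1\[C@@H](C)CCCC1(C)C | target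

**Step count and risks**

Total step count: 5. Longest linear sequence: 3 steps (1 → 2 → 4 → 13, or 5 → 6 → 7 → 13).

Most likely to fail, in this order:

Step 5 is the weakest point. The hindered aldehyde may add reversibly, and vinyl sulfone 11 may lose sulfinate directly to a 7',8'-alkyne. The alkoxide may also take a proton from the methyl groups on C9 or C13, from C18 or from C5' instead of C4, which would give cross-conjugated methylene isomers or β,β-carotene, and long exposure could erode C5'. The C6=C7 bond will in any case come out as a 6E/6Z pair that has to be equilibrated thermally and separated by crystallization. The fallback sets out from 4 and 5 and comes back at 13. Aldehyde 4 is turned into its enol triflate, [(6S)-2,2,6-trimethylcyclohexylidene]methyl trifluoromethanesulfonate F1 (Tf2O, 2,6-di-tert-butyl-4-methylpyridine, CH2Cl2). CrCl2 with catalytic NiCl2 in DMF converts this electrophile into an alkenylchromium reagent that adds 1,2 to the carbonyl group of 5 (Nozaki–Hiyama–Kishi reductive coupling of two electrophiles) and gives the bis-allylic alcohol (5'S)-5',8'-dihydro-β,β-caroten-8'-ol F2. A trace of HCl in EtOH–CH2Cl2 at −20 °C then ionizes this alcohol to the polyenyl cation, which loses H4 by E1 in the way retinol gives anhydroretinol, so 13 is reached by a cationic instead of a carbanionic long-range elimination.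

Step 4 comes second. The polyenyl cation may lose H4 to give the anhydro (retro) C30 hydrocarbon, or take up sulfinate at an inner carbon. The fallback sets out from 6 and comes back at 7. Acetylation (Ac2O, pyridine, 0 °C) gives all-E β-apo-8'-carotenyl acetate F3. Pd(PPh3)4 (3 mol %, zerovalent palladium) with PhSO2Na in THF–MeOH at 25 °C then makes 7 by Tsuji–Trost allylic substitution in a neutral medium, the sulfinate going to the unhindered terminus of the allyl-palladium complex.

Step 2 comes third. The hot protic acid may protonate the enol acetate instead of the alkene (Prins-type closure to p-menthane products), or allow a 1,5-hydride shift that would racemize C6. The fallback sets out from 2 and comes back at 4. Dry HCl in CH2Cl2 at −40 °C adds in the Markovnikov sense to the trisubstituted alkene and gives (3S)-7-chloro-3,7-dimethyloct-1-en-1-yl acetate F4. ZnCl2 in CH2Cl2 at −40 °C then ionizes only the tertiary chloride, so the enol acetate is alkylated intramolecularly under aprotic conditions (Reetz-type α-tert-alkylation), and aqueous work-up gives 4.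

**Further compounds**

F1 | step 5 | [(6S)-2,2,6-trimethylcyclohexylidene]methyl trifluoromethanesulfonate (either alkene geometry) | FC(F)(F)S(=O)(=O)OC=C1[C@@H](C)CCCC1(C)C
F2 | step 5 | (5'S)-5',8'-dihydro-β,β-caroten-8'-ol (either configuration at C8' and either C6'=C7' geometry) | CC1=C(C(C)(C)CCC1)/C=C/C(C)=C/C=C/C(C)=C/C=C/C=C(C)/C=C/C=C(C)/C(O)C=C2[C@@H](C)CCCC2(C)C
F3 | step 4 | all-E β-apo-8'-carotenyl acetate | CC1=C(C(C)(C)CCC1)/C=C/C(C)=C/C=C/C(C)=C/C=C/C=C(C)/C=C/C=C(C)/COC(C)=O
F4 | step 2 | (3S)-7-chloro-3,7-dimethyloct-1-en-1-yl acetate (E/Z mixture) | CC(=O)OC=C[C@@H](C)CCCC(C)(C)Cl
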